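Chroman numbering is used (O1, C2, C3, C4; fused ring A, pendant ring B). Everything rests on the C3–C4 bond: ring B at C3 and the hydroxyl at C4 are trans, the imprint of a syn H–B addition to a C3=C4 alkene, and both carbons map onto carbonyl carbons, C4 the formyl carbon ortho to O1 on ring A and C3 the ketone carbon on ring B. The precursor is therefore an aryl phenacyl ether; an intramolecular McMurry coupling closes the pyran ring as the isoflav-3-ene in one operation, and reagent-controlled hydroboration then sets both stereocentres. The hydroquinone of ring B comes from an Elbs oxidation and travels as benzyl ethers.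

Key step: step 6

Remark: 1 and 3 are taken as commercial, and the facial preference of (+)-α-pinene-derived IpcBH2 known for 1-arylcycloalkenes is assumed to hold for chromene 10 (if the opposite sense is found, the reagent from (−)-α-pinene is used).

Step 1
Reactants: 1 2,3,4-trimethoxyphenol
Product: 2 2-hydroxy-3,4,5-trimethoxybenzaldehyde
Conditions: MgCl2, Et3N, (CH2O)n, MeCN, reflux; aq HCl work-up
Reagents that add atoms: paraformaldehyde (formaldehyde), C=O
Why: Magnesium-mediated ortho-formylation of a phenol (Casnati–Skattebøl type): the magnesium phenoxide directs formaldehyde to the only free ortho position, and a second formaldehyde oxidises the resulting benzylic alkoxide to the aldehyde.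

Step 2
Reactants: 3 1-(2-hydroxy-3,4-dimethoxyphenyl)ethanone
Product: 5 1-(2,5-dihydroxy-3,4-dimethoxyphenyl)ethanone, via aryl sulfate potassium salt 4 (not isolated)
Conditions: K2S2O8, aq KOH, 10 °C to rt; then HCl, 90 °C, under N2
Reagents that add atoms: potassium peroxydisulfate, [K+].[K+].[O-]S(=O)(=O)OOS(=O)(=O)[O-]
Why: Elbs persulfate oxidation: the phenoxide attacks peroxydisulfate through its para carbon (both ortho positions are blocked by acetyl and methoxy), and acid hydrolysis of the aryl sulfate frees the second hydroxyl.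

Step 3
Reactants: 5 1-(2,5-dihydroxy-3,4-dimethoxyphenyl)ethanone
Product: 6 1-[2,5-bis(benzyloxy)-3,4-dimethoxyphenyl]ethanone
Conditions: BnBr, K2CO3, DMF, 70 °C
Reagents that add atoms: benzyl bromide, BrCc1ccccc1
Why: Williamson ether synthesis; excess BnBr in warm DMF also benzylates the hydrogen-bonded 2-OH, and the benzyl ethers should survive base, low-valent titanium, borane and alkaline peroxide.

Step 4
Reactants: 6 1-[2,5-bis(benzyloxy)-3,4-dimethoxyphenyl]ethanone
Product: 7 2-bromo-1-[2,5-bis(benzyloxy)-3,4-dimethoxyphenyl]ethanone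
Conditions: CuBr2, EtOAc–CHCl3, reflux
Reagents that add atoms: copper dibromide, Br[Cu]Br
Why: Heterogeneous α-bromination of an aryl methyl ketone with CuBr2, which brominates the enol selectively and should leave the electron-rich ring and the benzyl ethers untouched.

Step 5
Reactants: 2 2-hydroxy-3,4,5-trimethoxybenzaldehyde, 7 2-bromo-1-[2,5-bis(benzyloxy)-3,4-dimethoxyphenyl]ethanone
Product: 8 2-{2-[2,5-bis(benzyloxy)-3,4-dimethoxyphenyl]-2-oxoethoxy}-3,4,5-trimethoxybenzaldehyde
Conditions: K2CO3, acetone, rt
Reagents that add atoms: none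
Why: Williamson O-alkylation (SN2) of the salicylaldehyde phenoxide by the phenacyl bromide; the weak base and room temperature should hold back the Rap–Stoermer aldol cyclisation to a 2-aroylbenzofuran.

Step 6
Reactants: 8 2-{2-[2,5-bis(benzyloxy)-3,4-dimethoxyphenyl]-2-oxoethoxy}-3,4,5-trimethoxybenzaldehyde
Product: 10 3-[2,5-bis(benzyloxy)-3,4-dimethoxyphenyl]-6,7,8-trimethoxy-2H-chromene, via titanium pinacolate 9 (not isolated)
Conditions: TiCl4, Zn, pyridine, THF, reflux, slow addition of 8 (high dilution)
Reagents that add atoms: none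
Why: Low-valent titanium made from TiCl4 and Zn reduces the ring A aldehyde and the ring B aryl ketone to titanium-bound ketyls, which couple to the cyclic pinacolate 9 (C3–C4 bond) and are deoxygenated at reflux to the C3=C4 alkene. The closest known reaction type is the intramolecular McMurry coupling used for 2H-chromenes, benzofurans and indoles from two carbonyl groups held by a short heteroatom tether. The pyran ring closes by ketyl–ketyl coupling in which both C=O bonds lie outside the new six-membered ring (6-exo-trig at each carbonyl), templated by the O1–C2 ether link. No stereocentre is formed; the step fixes the ring alkene with ring B on C3 and hydrogen on C4, which step 7 turns into both stereocentres. The step needs ring closure to win over intermolecular coupling, which slow addition at high dilution secures, and over reductive cleavage of the aryloxy–CH2 bond next to the ketone, which the fast coupling of two neighbouring titanium-bound carbonyls should outrun. The aryl methyl and benzyl ethers are inert to the reagent.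

Step 7
Reactants: 10 3-[2,5-bis(benzyloxy)-3,4-dimethoxyphenyl]-6,7,8-trimethoxy-2H-chromene
Product: 12 (3S,4R)-3-[2,5-bis(benzyloxy)-3,4-dimethoxyphenyl]-6,7,8-trimethoxychroman-4-ol, via isopinocampheyl(chroman-4-yl)borane 11 (not isolated)
Conditions: IpcBH2 (from (+)-α-pinene), THF, −25 °C to 0 °C; then NaOH, H2O2, 0 °C to rt
Reagents that add atoms: hydrogen peroxide, OO
Why: Asymmetric hydroboration–oxidation with monoisopinocampheylborane: the bulky chiral borane puts boron on the less substituted C4 and hydrogen on C3 in a syn addition to one alkene face (reagent control), and oxidation with retention gives the 3,4-trans (3S,4R) alcohol, so both stereocentres are set here.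

Step 8
Reactants: 12 (3S,4R)-3-[2,5-bis(benzyloxy)-3,4-dimethoxyphenyl]-6,7,8-trimethoxychroman-4-ol
Product: 13 (3S,4R)-3-(2,5-dihydroxy-3,4-dimethoxyphenyl)-6,7,8-trimethoxychroman-4-ol
Conditions: H2 (1 atm), Pd/C, EtOAc, rt; filtration under argon
Reagents that add atoms: none
Why: Catalytic hydrogenolysis of the two aryl benzyl ethers under neutral conditions should be faster than hydrogenolysis of the C4 benzylic hydroxyl, and the absence of acid avoids ionisation at C4 and ring closure by the 2'-OH, so C3 and C4 stay untouched.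

Compound list
1 | 2,3,4-trimethoxyphenol | COc1ccc(O)c(OC)c1OC | starting material
2 | 2-hydroxy-3,4,5-trimethoxybenzaldehyde | COc1cc(C=O)c(O)c(OC)c1OC | intermediate
3 | 1-(2-hydroxy-3,4-dimethoxyphenyl)ethanone | CC(=O)c1ccc(OC)c(OC)c1O | starting material
4 | potassium 5-acetyl-4-hydroxy-2,3-dimethoxyphenyl sulfate | CC(=O)c1cc(OS(=O)(=O)[O-])c(OC)c(OC)c1O.[K+] | intermediate (not isolated)
5 | 1-(2,5-dihydroxy-3,4-dimethoxyphenyl)ethanone | CC(=O)c1cc(O)c(OC)c(OC)c1O | intermediate
6 | 1-[2,5-bis(benzyloxy)-3,4-dimethoxyphenyl]ethanone | CC(=O)c1cc(OCc2ccccc2)c(OC)c(OC)c1OCc1ccccc1 | intermediate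
7 | 2-bromo-1-[2,5-bis(benzyloxy)-3,4-dimethoxyphenyl]ethanone | O=C(CBr)c1cc(OCc2ccccc2)c(OC)c(OC)c1OCc1ccccc1 | intermediate
8 | 2-{2-[2,5-bis(benzyloxy)-3,4-dimethoxyphenyl]-2-oxoethoxy}-3,4,5-trimethoxybenzaldehyde | COc1cc(C=O)c(OCC(=O)c2cc(OCc3ccccc3)c(OC)c(OC)c2OCc2ccccc2)c(OC)c1OC | intermediate
9 | titanium-bound 3,4-diolate of 3-[2,5-bis(benzyloxy)-3,4-dimethoxyphenyl]-6,7,8-trimethoxychromane-3,4-diol (drawn as the free diol; configuration not controlled, both forms converge to 10) | COc1cc2c(c(OC)c1OC)OCC(O)(c1cc(OCc3ccccc3)c(OC)c(OC)c1OCc1ccccc1)C2O | intermediate (not isolated)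
10 | 3-[2,5-bis(benzyloxy)-3,4-dimethoxyphenyl]-6,7,8-trimethoxy-2H-chromene | COc1cc2c(c(OC)c1OC)OCC(c1cc(OCc3ccccc3)c(OC)c(OC)c1OCc1ccccc1)=C2 | intermediate
11 | isopinocampheyl{3,4-trans-3-[2,5-bis(benzyloxy)-3,4-dimethoxyphenyl]-6,7,8-trimethoxychroman-4-yl}borane (boron at C4 on the face later taken by the hydroxyl) | C[C@@H]1[C@H]2C[C@H](C2(C)C)C[C@H]1B[C@H]1c2cc(OC)c(OC)c(OC)c2OC[C@@H]1c1cc(OCc2ccccc2)c(OC)c(OC)c1OCc1ccccc1 | intermediate (not isolated)
12 | (3S,4R)-3-[2,5-bis(benzyloxy)-3,4-dimethoxyphenyl]-6,7,8-trimethoxychroman-4-ol | COc1cc2c(c(OC)c1OC)OC[C@H](c1cc(OCc3ccccc3)c(OC)c(OC)c1OCc1ccccc1)[C@H]2O | intermediate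
13 | (3S,4R)-3-(2,5-dihydroxy-3,4-dimethoxyphenyl)-6,7,8-trimethoxychroman-4-ol | COc1cc2c(c(OC)c1OC)OC[C@H](c1cc(O)c(OC)c(OC)c1O)[C@H]2O | target

Total step count: 8. Longest linear sequence: 7 steps (3 to 13, steps 2 to 8).

Steps most likely to fail

Step 6 may suffer reductive cleavage of the aryloxy–CH2 bond next to the ketone, or intermolecular coupling in place of ring closure. The fallback sets out from 8 and returns at 10. Double Wittig methylenation of the aldehyde and the ketone (Ph3PCH3Br, KOtBu, THF, 0 °C to rt) should give the diene 1-ethenyl-2-{[2-(2,5-bis(benzyloxy)-3,4-dimethoxyphenyl)prop-2-en-1-yl]oxy}-3,4,5-trimethoxybenzene F1. Ring-closing metathesis with the second-generation Grubbs catalyst RuCl2(=CHPh)(H2IMes)(PCy3) in CH2Cl2 at 40 °C then forms the same C3=C4 bond and gives 10.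

Step 7 may show insufficient facial selectivity, slow addition of the bulky borane to the hindered trisubstituted alkene, or partial boron placement at C3 under the electronic pull of ring A. The fallback sets out from 10 and returns at 12. Hydroboration with BH3·SMe2 in THF and oxidation with NaBO3 should give the racemic alcohol (±)-trans-3-[2,5-bis(benzyloxy)-3,4-dimethoxyphenyl]-6,7,8-trimethoxychroman-4-ol F2. Esterification with (S)-methoxy(phenyl)acetic acid (DCC, DMAP, CH2Cl2) gives two diastereomeric esters. The ester of the (3S,4R) alcohol, (3S,4R)-3-[2,5-bis(benzyloxy)-3,4-dimethoxyphenyl]-6,7,8-trimethoxychroman-4-yl (2S)-methoxy(phenyl)acetate F3, is separated by chromatography or crystallisation, the other diastereomer being removed. LiOH in THF–H2O then returns 12.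

Step 2 may give low conversion and oxidative degradation of the electron-rich phenoxide. The fallback sets out from 3 and returns at 5. Duff formylation (hexamethylenetetramine, CF3CO2H, 80 °C, then aq HCl) at the only activated free position, para to the hydroxyl, should give 5-acetyl-4-hydroxy-2,3-dimethoxybenzaldehyde F4. Dakin oxidation (H2O2, aq NaOH, 0 °C), in which the aldehyde should react before the hydrogen-bonded ketone, and hydrolysis of the aryl formate return 5.

Further compounds
F1 | step 6 | 1-ethenyl-2-{[2-(2,5-bis(benzyloxy)-3,4-dimethoxyphenyl)prop-2-en-1-yl]oxy}-3,4,5-trimethoxybenzene | COc1cc(C=C)c(OCC(=C)c2cc(OCc3ccccc3)c(OC)c(OC)c2OCc2ccccc2)c(OC)c1OC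
F2 | step 7 | (±)-trans-3-[2,5-bis(benzyloxy)-3,4-dimethoxyphenyl]-6,7,8-trimethoxychroman-4-ol (racemate of 12, both enantiomers written) | COc1cc2c(c(OC)c1OC)OC[C@H](c1cc(OCc3ccccc3)c(OC)c(OC)c1OCc1ccccc1)[C@H]2O.COc1cc2c(c(OC)c1OC)OC[C@@H](c1cc(OCc3ccccc3)c(OC)c(OC)c1OCc1ccccc1)[C@@H]2O
F3 | step 7 | (3S,4R)-3-[2,5-bis(benzyloxy)-3,4-dimethoxyphenyl]-6,7,8-trimethoxychroman-4-yl (2S)-methoxy(phenyl)acetate | CO[C@H](C(=O)O[C@H]1c2cc(OC)c(OC)c(OC)c2OC[C@@H]1c1cc(OCc2ccccc2)c(OC)c(OC)c1OCc1ccccc1)c1ccccc1
F4 | step 2 | 5-acetyl-4-hydroxy-2,3-dimethoxybenzaldehyde | CC(=O)c1cc(C=O)c(OC)c(OC)c1O
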